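**Strategy.** Dicitrinone H is cut at C8–C8a of the left carbocycle. The feature exploited is the C7–CH(CH3)–C7′ bridge, flanked by oxygenated C8 and C6′. O6′, C8, C7, the bridge carbon, C7′ and C6′ can be tied into a six-membered dihydrocoumarin ring that the target lacks. Within that flat temporary ring the bridge stereocentre is set by asymmetric conjugate reduction. The precursor is this lactone, acylated at C7 by an (E)-tetrasubstituted enoyl chain carrying C3 and C4. Base then cleaves C8–O6′ to an acylketene, closes C8–C8a by 6π-electrocyclisation, creates the left resorcinol ring and releases the 6′-OH in one operation. Deprotection and orthoformate annulation finish the synthesis.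

Key step: step 19

**Remarks on the chemistry**
- Numbering: isochromene numbering for both halves, with the lactone (right) half primed. "Bridge" is the CH(CH3) carbon between C7 and C7′. TBS = tert-butyldimethylsilyl, MOM = methoxymethyl.
- Anti opening of (2S,3S)-2,3-epoxybutane gives the (2S,3S)-carbinol (3′,4′-cis series). The target needs (3′R,4′S), so the carbinol carbon is inverted in step 4.
- The 8′-OH is carried as a MOM ether from step 9 to step 20. The key-step substrate then has one acidic site only, and O6′ is the only phenoxide that can leave or return.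
- The acyl chain of the precursor is a mono-enoyl group. It becomes a dienolate only in the flask of step 19.
- Assumption: (R)-DTBM-SEGPHOS is taken to deliver hydride to the face that gives the (S)-bridge, by analogy with other 4-substituted coumarins. Should the first run show the opposite sense, the (S)-ligand is used with no other change.

**Right half**

Step 1
Reactants: 1 1-bromo-3,5-dimethoxybenzene
Product: 3 2-bromo-4,6-dimethoxybenzaldehyde, via iminium chloride 2 (not isolated)
Conditions: POCl3, DMF, 0 → 90 °C; then ice–water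
Reagents that add atoms: N,N-dimethylformamide CN(C)C=O; water O
Why: Vilsmeier–Haack formylation, in which the chloroiminium ion should attack the carbon para to one methoxy group and ortho to the other (next to Br) rather than the site enclosed by both methoxy groups.

Step 2
Reactants: 3 2-bromo-4,6-dimethoxybenzaldehyde
Product: 4 1-bromo-3,5-dimethoxy-2-methylbenzene
Conditions: Et3SiH (3 equiv), CF3CO2H, CH2Cl2, 0 °C → rt
Reagents that add atoms: none
Why: Ionic hydrogenation, in which the electron-rich aldehyde is reduced twice through the stabilised 2,4-dimethoxybenzyl cation while the aryl bromide is inert.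

Step 3
Reactants: 4 1-bromo-3,5-dimethoxy-2-methylbenzene; 5 (2S,3S)-2,3-epoxybutane
Product: 7 (2S,3S)-3-(3,5-dimethoxy-2-methylphenyl)butan-2-ol, via arylmagnesium bromide 6 (not isolated)
Conditions: Mg, THF, reflux; then CuI (10 mol %), 5, −30 → 0 °C; aq NH4Cl
Reagents that add atoms: none
Why: Copper-catalysed Grignard opening of an epoxide by SN2 attack with inversion; both carbons of the C2-symmetric epoxide give the same product, which sets C4′ (S) and leaves the carbinol carbon (S).

Step 4
Reactants: 7 (2S,3S)-3-(3,5-dimethoxy-2-methylphenyl)butan-2-ol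
Product: 9 (2R,3S)-3-(3,5-dimethoxy-2-methylphenyl)butan-2-ol, via 4-nitrobenzoate 8 (not isolated)
Conditions: PPh3, DIAD, 4-O2NC6H4CO2H, THF, 0 °C → rt; then MeOH, K2CO3 (0.2 equiv), rt
Reagents that add atoms: 4-nitrobenzoic acid O=C(O)c1ccc(cc1)[N+](=O)[O-]
Why: Mitsunobu inversion, in which carboxylate displaces the oxyphosphonium group by SN2 and turns the carbinol carbon from S to R (sets C3′), and the following methanolysis breaks only the acyl–O bond so the new configuration is kept.

Step 5
Reactants: 9 (2R,3S)-3-(3,5-dimethoxy-2-methylphenyl)butan-2-ol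
Product: 10 (2R,3S)-3-(2-bromo-3,5-dimethoxy-6-methylphenyl)butan-2-ol
Conditions: NBS (1.0 equiv), MeCN, 0 °C
Reagents that add atoms: N-bromosuccinimide O=C1CCC(=O)N1Br
Why: Electrophilic aromatic bromination, para-selective for anisoles in MeCN, should take the carbon para to one methoxy group (future C8a′) and leave the carbon between the two methoxy groups (future C7′) free.

Step 6
Reactants: 10 (2R,3S)-3-(2-bromo-3,5-dimethoxy-6-methylphenyl)butan-2-ol
Product: 13 (3R,4S)-6,8-dimethoxy-3,4,5-trimethylisochroman-1-one, via dilithio species 11 (not isolated), via hydroxy acid 12 (not isolated)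
Conditions: n-BuLi (2.2 equiv), THF, −78 °C; CO2 (g); then 2 M HCl, rt
Reagents that add atoms: carbon dioxide O=C=O
Why: Bromine–lithium exchange on the lithium alkoxide, carboxylation and acid-driven δ-lactonisation by acyl substitution, so the C3′–O bond and both stereocentres are untouched.

Step 7
Reactants: 13 (3R,4S)-6,8-dimethoxy-3,4,5-trimethylisochroman-1-one
Product: 14 (3R,4S)-6,8-dihydroxy-3,4,5-trimethylisochroman-1-one
Conditions: BBr3 (4 equiv), CH2Cl2, −78 °C → rt; then H2O
Reagents that add atoms: none
Why: Lewis-acid cleavage of aryl methyl ethers, a standard operation on dimethoxydihydroisocoumarins in which the lactone survives.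

Step 8
Reactants: 14 (3R,4S)-6,8-dihydroxy-3,4,5-trimethylisochroman-1-one; 15 ethyl acetoacetate
Product: 16 4-methylcoumarin lactone (pyranone ring O6′–C8(=O)–C7H=C(CH3)–C7′ fused to the (3′R,4′S)-8′-hydroxy-3′,4′,5′-trimethylisochroman-1′-one core)
Conditions: 15 (1.5 equiv), MeSO3H, rt → 50 °C
Reagents that add atoms: none
Why: Pechmann condensation, in which C7′ is the only free ring carbon and ring closure should use O6′ because the 8′-OH is tied up by its hydrogen bond to C1′=O, as in the classical formation of 5-hydroxy-4-methylcoumarin-6-carboxylates from β-resorcylic esters.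

Step 9
Reactants: 16 4-methylcoumarin lactone
Product: 17 8′-O-MOM 4-methylcoumarin lactone
Conditions: NaH, MOMCl, DMF, 0 °C → rt
Reagents that add atoms: chloromethyl methyl ether COCCl
Why: Williamson-type O-alkylation of the only hydroxyl group by a small and reactive electrophile that tolerates the crowded chelated position.

Step 10
Reactants: 17 8′-O-MOM 4-methylcoumarin lactone
Product: 19 (S)-bridge 4-methyl-3,4-dihydrocoumarin lactone (8′-O-MOM; 3′R,4′S), via boron enolate 18 (not isolated)
Conditions: CuCl (5 mol %), NaOt-Bu (5 mol %), (R)-DTBM-SEGPHOS (5.5 mol %), HBpin (1.5 equiv), toluene, rt; then H2O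
Reagents that add atoms: none
Why: CuH-catalysed asymmetric conjugate reduction of a coumarin (1,4-hydroboration), in which the ligated monovalent copper hydride adds hydride to the bridge carbon from the face chosen by the bisphosphine and sets the bridge as S, while the boron enolate blocks further reduction of the lactone carbonyl.

**Left chain**

Step 11
Reactants: 20 ethyl (R)-3-hydroxybutanoate
Product: 22 ethyl (2R,3R)-3-hydroxy-2-methylbutanoate, via dilithio enolate 21 (not isolated)
Conditions: LiN(i-Pr)2 (2.2 equiv), THF, −78 → −20 °C; MeI, DMPU, −78 → 0 °C; aq NH4Cl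
Reagents that add atoms: iodomethane CI
Why: Fráter–Seebach alkylation, in which the lithium-chelated alkoxide enolate is methylated opposite to the carbinol methyl group to give the anti product and thereby C4 of the target (C3 comes from the chiral pool).

Step 12
Reactants: 22 ethyl (2R,3R)-3-hydroxy-2-methylbutanoate
Product: 23 ethyl (2R,3R)-3-(TBS-oxy)-2-methylbutanoate
Conditions: TBSCl, imidazole, DMF, rt
Reagents that add atoms: tert-butyldimethylsilyl chloride CC(C)(C)[Si](C)(C)Cl
Why: Standard imidazole-promoted silylation of a secondary alcohol, giving an ether stable to all basic steps that follow.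

Step 13
Reactants: 23 ethyl (2R,3R)-3-(TBS-oxy)-2-methylbutanoate
Product: 24 (2R,3R)-3-(TBS-oxy)-2-methylbutanoic acid
Conditions: LiOH, THF/MeOH/H2O, rt; then 1 M HCl to pH 4, 0 °C
Reagents that add atoms: lithium hydroxide [Li+].[OH-]
Why: Saponification at room temperature, mild enough that neither α-epimerisation nor β-elimination of the silyloxy group should occur.

Step 14
Reactants: 24 (2R,3R)-3-(TBS-oxy)-2-methylbutanoic acid; 25 3-ethoxy-2-methyl-3-oxopropanoic acid (ethyl hydrogen methylmalonate)
Product: 28 ethyl (4R,5R)-5-(TBS-oxy)-2,4-dimethyl-3-oxohexanoate (C2 epimers), via acyl imidazolide 26 (not isolated), via magnesium enolate 27 (not isolated)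
Conditions: 24, CDI, THF, rt; separately 25, i-PrMgCl (2 equiv), THF, 0 °C → rt; combine, rt → 40 °C; then 1 M HCl, 0 °C
Reagents that add atoms: none
Why: Decarboxylative Claisen condensation of a magnesium malonate half-ester enolate with an acyl imidazolide (Masamune–Brooks type), near-neutral conditions under which the α-stereocentre (future C4) should not epimerise.

Step 15
Reactants: 28 ethyl (4R,5R)-5-(TBS-oxy)-2,4-dimethyl-3-oxohexanoate
Product: 29 ethyl (2Z,4R,5R)-5-(TBS-oxy)-2,4-dimethyl-3-(trifluoromethylsulfonyloxy)hex-2-enoate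
Conditions: LiOSO2CF3, Et3N, Tf2O, CH2Cl2, −78 → 0 °C
Reagents that add atoms: trifluoromethanesulfonic anhydride O=S(=O)(OS(=O)(=O)C(F)(F)F)C(F)(F)F
Why: O-sulfonylation of a lithium-chelated β-keto ester enolate, in which chelation holds the enolate oxygen cis to the ester carbonyl so the (Z)-enol triflate should form, and the far more acidic C2–H shields C4 from enolisation.

Step 16
Reactants: 29 ethyl (2Z,4R,5R)-5-(TBS-oxy)-2,4-dimethyl-3-(trifluoromethylsulfonyloxy)hex-2-enoate
Product: 30 ethyl (2E,4S,5R)-5-(TBS-oxy)-2,3,4-trimethylhex-2-enoate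
Conditions: MeZnCl (2 equiv), Pd(PPh3)4 (5 mol %), THF, rt → 50 °C
Reagents that add atoms: methylzinc chloride C[Zn]Cl
Why: Negishi coupling, in which oxidative addition of zerovalent palladium, transmetalation and reductive elimination proceed with retention, so the new methyl group (future C8a) ends up cis to the ester (the C4 descriptor changes only through CIP ranking).

Step 17
Reactants: 30 ethyl (2E,4S,5R)-5-(TBS-oxy)-2,3,4-trimethylhex-2-enoate
Product: 31 (2E,4S,5R)-5-(TBS-oxy)-2,3,4-trimethylhex-2-enoic acid
Conditions: LiOH·H2O, THF/MeOH/H2O, 60 °C; then 1 M HCl to pH 4, 0 °C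
Reagents that add atoms: lithium hydroxide [Li+].[OH-]
Why: Saponification of a hindered enoate needs warming, but hydroxide is too weak to form the dienolate, so alkene geometry and C4 should hold, and a secondary TBS ether is stable to aqueous base.

**Union, key step and endgame**

Step 18
Reactants: 19 (S)-bridge 4-methyl-3,4-dihydrocoumarin lactone; 31 (2E,4S,5R)-5-(TBS-oxy)-2,3,4-trimethylhex-2-enoic acid
Product: 34 3-acyl-4-methyldihydrocoumarin lactone (C7 bears the (2E,4S,5R)-5-(TBS-oxy)-2,3,4-trimethylhex-2-enoyl group; bridge S; 8′-O-MOM; 3′R,4′S; C7 unassigned), via acid chloride 32 (not isolated), via lithium enolate 33 (not isolated)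
Conditions: 31, 1-chloro-N,N,2-trimethylprop-1-en-1-amine, CH2Cl2, 0 °C → rt, concentrate; separately 19, LiN(SiMe3)2 (2.2 equiv), THF, −78 °C; add 32, −78 °C; AcOH quench
Reagents that add atoms: none
Why: Crossed Claisen-type C-acylation of a lactone lithium enolate by an acid chloride made under neutral conditions, with the second equivalent of base storing the product as its stabilised enolate; the C7 configuration is irrelevant because this centre is enolisable and becomes sp2.

Step 19
Reactants: 34 3-acyl-4-methyldihydrocoumarin lactone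
Product: 38 bridged bis-arene (left 6,8-dihydroxy-5-methylphenyl ring with H at C8a and the (2S,3R)-3-(TBS-oxy)butan-2-yl chain at C4a; bridge S; right lactone with free 6′-OH and 8′-O-MOM), via acylketene phenoxide 35 (not isolated), via dienylketene 36 (not isolated), via cyclohexadienone 37 (not isolated)
Conditions: KN(SiMe3)2 (3.5 equiv), degassed THF (0.01 M), −78 °C → rt, then 45 °C if needed; AcOH, 0 °C
Reagents that add atoms: none
Why: Proposed new method: KN(SiMe3)2 first forms the C7 enolate of the β-keto aryl lactone, which on warming should expel the para-acyl-stabilised O6′ phenoxide (E1cB) to give acylketene 35, further base removes a proton from the C8a methyl group to give oxido-dienylketene 36, C8–C8a closure gives dienone 37, and loss of the second C8a proton aromatises it irreversibly. The closest known reaction types are the E1cB or thermal generation of acylketenes from aryl β-keto esters and dioxinones and the 6π-electrocyclisation of dienylketenes to phenols in benzannulation chemistry, and a direct vinylogous Dieckmann attack of C8a on the lactone carbonyl would lead to the same product. The one ring closed, the left carbocycle, forms by thermal disrotatory 6π closure of the C8a=C4a–C5=C6–C7=C8 array (in polar terms a 6-exo-dig attack of C8a on the sp carbon C8), while the temporary lactone ring is opened, so 34 and 38 are isomers. No stereocentre is created, and the bridge carbon, C3, C4, C3′ and C4′ should survive because the bridge C–H is not acidified and carries no β-leaving group. The step needs deprotonation at C8a and not at the C4 methine (which would eject silanolate), and the (E)-alkene secures this by holding the primary C8a methyl cis to the C6 carbonyl, while the right lactone, an alkyl aroate without α-hydrogen, cannot enter an E1cB path and the MOM group removes the only other acidic site. Re-addition of O6′ to the ketene only regenerates the enolate of 34 and rotation about C5–C6 in the cross-conjugated anion supplies the s-cis rotamer, so the equilibria are drained by aromatisation, and high dilution suppresses intermolecular ketene capture.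

Step 20
Reactants: 38 bridged bis-arene
Product: 39 pentaol (free C3-OH; 6-OH; 8-OH; 6′-OH; 8′-OH; bridge S; 3R,4S,3′R,4′S)
Conditions: HCl (1.25 M in MeOH), rt → 40 °C
Reagents that add atoms: none
Why: Acid methanolysis removes the secondary TBS ether and the carbonyl-activated aryl MOM acetal together, under conditions mild enough that retro-Friedel–Crafts cleavage at the diarylethane bridge should not start.

Step 21
Reactants: 39 pentaol
Product: 41 dicitrinone H, via ethoxy acetal 40 (not isolated)
Conditions: HC(OEt)3 (10 equiv), CF3CO2H, CH2Cl2, 0 °C → rt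
Reagents that add atoms: triethyl orthoformate CCOC(OCC)OCC
Why: Orthoformate formylation with oxa-Pictet–Spengler-type ring closure, a known way to build this quinone methide on 5-alkylresorcinols: the C3 hydroxyl exchanges onto the orthoester, the dialkoxycarbenium ion attacks C8a (the only unsubstituted ring carbon in the molecule, ortho to 8-OH and para to 6-OH), and loss of ethanol from 40 gives the C8=O/C6-OH quinone methide; no stereocentre is touched, and the bridge descriptor changes from S to R only because C7 now outranks C7′.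

**Compound list**

1 | 1-bromo-3,5-dimethoxybenzene | COc1cc(Br)cc(OC)c1 | starting material
2 | (2-bromo-4,6-dimethoxybenzylidene)dimethyliminium chloride | C[N+](C)=Cc1c(Br)cc(OC)cc1OC.[Cl-] | intermediate
3 | 2-bromo-4,6-dimethoxybenzaldehyde | O=Cc1c(Br)cc(OC)cc1OC | intermediate
4 | 1-bromo-3,5-dimethoxy-2-methylbenzene | Cc1c(Br)cc(OC)cc1OC | intermediate
5 | (2S,3S)-2,3-epoxybutane | C[C@@H]1O[C@H]1C | starting material
6 | (3,5-dimethoxy-2-methylphenyl)magnesium bromide | Cc1c([Mg]Br)cc(OC)cc1OC | intermediate
7 | (2S,3S)-3-(3,5-dimethoxy-2-methylphenyl)butan-2-ol | C[C@H](O)[C@@H](C)c1cc(OC)cc(OC)c1C | intermediate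
8 | (2R,3S)-3-(3,5-dimethoxy-2-methylphenyl)butan-2-yl 4-nitrobenzoate | C[C@@H](OC(=O)c1ccc(cc1)[N+](=O)[O-])[C@@H](C)c2cc(OC)cc(OC)c2C | intermediate
9 | (2R,3S)-3-(3,5-dimethoxy-2-methylphenyl)butan-2-ol | C[C@@H](O)[C@@H](C)c1cc(OC)cc(OC)c1C | intermediate
10 | (2R,3S)-3-(2-bromo-3,5-dimethoxy-6-methylphenyl)butan-2-ol | C[C@@H](O)[C@@H](C)c1c(Br)c(OC)cc(OC)c1C | intermediate
11 | dilithio species (lithium alkoxide and aryllithium from 10) | C[C@@H](O[Li])[C@@H](C)c1c([Li])c(OC)cc(OC)c1C | intermediate
12 | 2-[(2S,3R)-3-hydroxybutan-2-yl]-4,6-dimethoxy-3-methylbenzoic acid | C[C@@H](O)[C@@H](C)c1c(C(=O)O)c(OC)cc(OC)c1C | intermediate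
13 | (3R,4S)-6,8-dimethoxy-3,4,5-trimethylisochroman-1-one | COc1cc(OC)c(C)c2c1C(=O)O[C@H](C)[C@H]2C | intermediate
14 | (3R,4S)-6,8-dihydroxy-3,4,5-trimethylisochroman-1-one | Oc1cc(O)c(C)c2c1C(=O)O[C@H](C)[C@H]2C | intermediate
15 | ethyl acetoacetate | CCOC(=O)CC(C)=O | starting material
16 | 4-methylcoumarin fused at C6′–C7′ of the (3′R,4′S)-lactone, 8′-OH free | CC1=CC(=O)Oc2c(C)c3c(c(O)c12)C(=O)O[C@H](C)[C@H]3C | intermediate
17 | 8′-O-MOM ether of 16 | CC1=CC(=O)Oc2c(C)c3c(c(OCOC)c12)C(=O)O[C@H](C)[C@H]3C | intermediate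
18 | pinacolboryl ketene acetal of 19 (bridge S) | C[C@H]1C=C(OB4OC(C)(C)C(C)(C)O4)Oc2c(C)c3c(c(OCOC)c12)C(=O)O[C@H](C)[C@H]3C | intermediate
19 | (S)-bridge 4-methyl-3,4-dihydrocoumarin lactone, 8′-O-MOM | C[C@H]1CC(=O)Oc2c(C)c3c(c(OCOC)c12)C(=O)O[C@H](C)[C@H]3C | intermediate
20 | ethyl (R)-3-hydroxybutanoate | CCOC(=O)C[C@@H](C)O | starting material
21 | dilithio alkoxide enolate of 20 | CCOC(O[Li])=C[C@@H](C)O[Li] | intermediate
22 | ethyl (2R,3R)-3-hydroxy-2-methylbutanoate | C[C@@H](O)[C@@H](C)C(=O)OCC | intermediate
23 | ethyl (2R,3R)-3-(TBS-oxy)-2-methylbutanoate | C[C@@H](O[Si](C)(C)C(C)(C)C)[C@@H](C)C(=O)OCC | intermediate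
24 | (2R,3R)-3-(TBS-oxy)-2-methylbutanoic acid | C[C@@H](O[Si](C)(C)C(C)(C)C)[C@@H](C)C(=O)O | intermediate
25 | 3-ethoxy-2-methyl-3-oxopropanoic acid | CCOC(=O)C(C)C(=O)O | starting material
26 | 1-[(2R,3R)-3-(TBS-oxy)-2-methylbutanoyl]imidazole | C[C@@H](O[Si](C)(C)C(C)(C)C)[C@@H](C)C(=O)n1ccnc1 | intermediate
27 | bis(chloromagnesium) enolate carboxylate of 25 | CCOC(O[Mg]Cl)=C(C)C(=O)O[Mg]Cl | intermediate
28 | ethyl (4R,5R)-5-(TBS-oxy)-2,4-dimethyl-3-oxohexanoate | C[C@@H](O[Si](C)(C)C(C)(C)C)[C@@H](C)C(=O)C(C)C(=O)OCC | intermediate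
29 | ethyl (2Z,4R,5R)-5-(TBS-oxy)-2,4-dimethyl-3-(trifluoromethylsulfonyloxy)hex-2-enoate | C[C@@H](O[Si](C)(C)C(C)(C)C)[C@@H](C)/C(OS(=O)(=O)C(F)(F)F)=C(C)/C(=O)OCC | intermediate
30 | ethyl (2E,4S,5R)-5-(TBS-oxy)-2,3,4-trimethylhex-2-enoate | C[C@@H](O[Si](C)(C)C(C)(C)C)[C@@H](C)/C(C)=C(C)/C(=O)OCC | intermediate
31 | (2E,4S,5R)-5-(TBS-oxy)-2,3,4-trimethylhex-2-enoic acid | C[C@@H](O[Si](C)(C)C(C)(C)C)[C@@H](C)/C(C)=C(C)/C(=O)O | intermediate
32 | (2E,4S,5R)-5-(TBS-oxy)-2,3,4-trimethylhex-2-enoyl chloride | C[C@@H](O[Si](C)(C)C(C)(C)C)[C@@H](C)/C(C)=C(C)/C(=O)Cl | intermediate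
33 | lithium enolate of 19 | C[C@H]1C=C(O[Li])Oc2c(C)c3c(c(OCOC)c12)C(=O)O[C@H](C)[C@H]3C | intermediate
34 | 3-acyl-4-methyldihydrocoumarin lactone (key-step precursor, C7 unassigned) | C[C@@H](O[Si](C)(C)C(C)(C)C)[C@@H](C)/C(C)=C(C)/C(=O)C1C(=O)Oc2c(C)c3c(c(OCOC)c2[C@H]1C)C(=O)O[C@H](C)[C@H]3C | intermediate
35 | acylketene with potassium O6′ phenoxide | C[C@@H](O[Si](C)(C)C(C)(C)C)[C@@H](C)/C(C)=C(C)/C(=O)C(=C=O)[C@H](C)c1c([O-])c(C)c2c(c1OCOC)C(=O)O[C@H](C)[C@H]2C.[K+] | intermediate
36 | oxido-dienylketene (dipotassium salt) | C[C@@H](O[Si](C)(C)C(C)(C)C)[C@@H](C)C(=C)C(C)=C([O-])C(=C=O)[C@H](C)c1c([O-])c(C)c2c(c1OCOC)C(=O)O[C@H](C)[C@H]2C.[K+].[K+] | intermediate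
37 | cyclohexadienone with C8a as CH2 (dipotassium salt) | C[C@@H](O[Si](C)(C)C(C)(C)C)[C@@H](C)C1=C(C)C([O-])=C(C(=O)C1)[C@H](C)c2c([O-])c(C)c3c(c2OCOC)C(=O)O[C@H](C)[C@H]3C.[K+].[K+] | intermediate
38 | bridged bis-arene (key-step product, 3-O-TBS, 8′-O-MOM, bridge S) | C[C@@H](O[Si](C)(C)C(C)(C)C)[C@@H](C)c1cc(O)c(c(O)c1C)[C@H](C)c2c(O)c(C)c3c(c2OCOC)C(=O)O[C@H](C)[C@H]3C | intermediate
39 | pentaol (fully deprotected bis-arene, bridge S) | C[C@@H](O)[C@@H](C)c1cc(O)c(c(O)c1C)[C@H](C)c2c(O)c(C)c3c(c2O)C(=O)O[C@H](C)[C@H]3C | intermediate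
40 | 1-ethoxyisochroman acetal (C1 epimers) | CCOC1O[C@H](C)[C@@H](C)c2c(C)c(O)c([C@H](C)c3c(O)c(C)c4c(c3O)C(=O)O[C@H](C)[C@H]4C)c(O)c12 | intermediate
41 | dicitrinone H (3R,4S; bridge R; 3′R,4′S) | CC1=C2C(=CO[C@H](C)[C@H]2C)C(=O)C([C@H](C)c2c(O)c(C)c3c(c2O)C(=O)O[C@H](C)[C@H]3C)=C1O | target

**Step count**

Total steps: 21. Longest linear sequence: 14 (steps 1–10, then 18–21). The left chain adds 7 steps (11–17).

**Steps most likely to fail**

1. Step 19.
   - Risk: the stabilised C7 enolate may persist without expelling the phenoxide. The amide base may add to the ketene instead of deprotonating C8a. Deprotonation at the benzylic C4′ position may trigger β-elimination of the right lactone carboxylate.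
   - Fallback (known chemistry), setting out from 9 and 14 and returning at 39. Compound 9 is demethylated with NaSEt in DMF at 140 °C to (2R,3S)-3-(3,5-dihydroxy-2-methylphenyl)butan-2-ol F1. Compound 14 is C-acetylated at its only free ring carbon (Ac2O, BF3·OEt2, Friedel–Crafts/Fries) to the 7′-acetyl lactone F2, and this is reduced with NaBH4 to the 1-hydroxyethyl lactone F3. A chiral phosphoric acid (or TsOH) dehydrates F3 to the ortho-quinone methide F4. F4 is intercepted by F1 in a Friedel–Crafts-type conjugate addition at C7, the carbon between the two hydroxyls, which is less crowded than C8a next to the sec-alkyl chain. This should give 39 together with its bridge epimer F5, which is removed by chromatography before step 21.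

2. Step 18.
   - Risk: O-acylation of the enolate, premature E1cB opening of the aryl lactone enolate, or dehydrochlorination of the acid chloride by the excess base.
   - Fallback, setting out from 30 and 19 and returning at 34. Ester 30 is reduced with i-Bu2AlH to the allylic alcohol F6, which is oxidised with MnO2 to the enal F7. Lithium enolate 33, made from 19 with one equivalent of LiN(SiMe3)2 at −78 °C, adds to F7 in an aldol reaction to give the β-hydroxy lactone F8. Dess–Martin oxidation of F8 gives 34.

3. Step 10.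
   - Risk: slow hydride transfer to the peri-crowded bridge carbon, or poor facial selectivity.
   - Fallback, setting out from 17 and returning at 19. Catalyst control is given up. Hydrogenation over Pd/C (H2, EtOAc) reduces the coumarin C=C bond to 19 and its (R)-bridge epimer F9. These are diastereomers because of C3′ and C4′, so they can be separated by chromatography or crystallisation. F9 is recycled to 17 by DDQ dehydrogenation.

Further compounds
F1 | step 19 | (2R,3S)-3-(3,5-dihydroxy-2-methylphenyl)butan-2-ol | C[C@@H](O)[C@@H](C)c1cc(O)cc(O)c1C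
F2 | step 19 | (3R,4S)-7-acetyl-6,8-dihydroxy-3,4,5-trimethylisochroman-1-one | CC(=O)c1c(O)c(C)c2c(c1O)C(=O)O[C@H](C)[C@H]2C
F3 | step 19 | (3R,4S)-6,8-dihydroxy-7-(1-hydroxyethyl)-3,4,5-trimethylisochroman-1-one (carbinol epimers) | CC(O)c1c(O)c(C)c2c(c1O)C(=O)O[C@H](C)[C@H]2C
F4 | step 19 | 7′-ethylidene ortho-quinone methide of the right lactone | CC=C1C(=O)C(C)=C2C(C(=O)O[C@H](C)[C@H]2C)=C1O
F5 | step 19 | bridge epimer of pentaol 39 | C[C@@H](O)[C@@H](C)c1cc(O)c(c(O)c1C)[C@@H](C)c2c(O)c(C)c3c(c2O)C(=O)O[C@H](C)[C@H]3C
F6 | step 18 | (2E,4S,5R)-5-(TBS-oxy)-2,3,4-trimethylhex-2-en-1-ol | C[C@@H](O[Si](C)(C)C(C)(C)C)[C@@H](C)/C(C)=C(C)/CO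
F7 | step 18 | (2E,4S,5R)-5-(TBS-oxy)-2,3,4-trimethylhex-2-enal | C[C@@H](O[Si](C)(C)C(C)(C)C)[C@@H](C)/C(C)=C(C)/C=O
F8 | step 18 | aldol adduct of 33 and F7 (C6 and C7 unassigned) | C[C@@H](O[Si](C)(C)C(C)(C)C)[C@@H](C)/C(C)=C(C)/C(O)C1C(=O)Oc2c(C)c3c(c(OCOC)c2[C@H]1C)C(=O)O[C@H](C)[C@H]3C
F9 | step 10 | (R)-bridge epimer of 19 | C[C@@H]1CC(=O)Oc2c(C)c3c(c(OCOC)c12)C(=O)O[C@H](C)[C@H]3C
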